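The γ-lactone ring (O, C7, C8, C17, C19) is cut at O–C7 and C17–C19. This excises CO2 and exposes a hidden pseudo-C2-symmetric pentitol, C6–C10, centred on C8: once C7 is inverted, C7 and C9 are homochiral. The precursor is thus a D-arabitol-derived bis(epoxide) whose central carbon C8 bears a vinyl triflate (C17). Palladium-catalysed cathodic carboxylation makes C17–C19, and the carboxylate opens one epoxide at C7. One operation builds the lactone, sets C7 and C8, frees O6 and spares the C9–C10 epoxide. That arm later carries a Diels–Alder construction of the cyclohexene ring. Nozaki–Hiyama–Kishi closure at C4–C5 forms the ten-membered ring.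

Key step: step 7

Numbering (briarane):
- C1 is the quaternary ring-fusion carbon (C15 methyl).
- C2 bears OAc, C3 bears OH, C4 bears the hexanoate.
- C5 (C16 methyl)=C6.
- C7 bears the lactone O, C8 bears OH, C9 bears OAc.
- C10 is the ring-fusion CH.
- C11 bears OH and the C20 methyl, C12 bears OH, and C13=C14.
- C17 bears OH and the C18 methyl; C19 is the lactone C=O.
- "Up" on the lactone ring is the face that carries C6.

Assumption: the Diels–Alder adduct 23 is drawn as the endo isomer. The exo isomer differs only at C11 and C14, keeps OAc and CH3 cis, and both centres are erased in step 16.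

Step 1
Reactants: 1 D-arabitol
Product: 2 1,2:4,5-bis-O-(pentan-3-ylidene)-D-arabitol
Conditions: 3,3-dimethoxypentane, camphorsulfonic acid (cat.), THF, reflux
Reagents that add atoms: 3,3-dimethoxypentane, CCC(OC)(OC)CC
Why: Acid-catalysed transketalisation under thermodynamic control ties each terminal 1,2-diol into a dioxolane and leaves only the central C8 hydroxyl free, without touching C7 or C9.

Step 2
Reactants: 2 bis-ketal alcohol
Product: 3 bis[(4R)-2,2-diethyl-1,3-dioxolan-4-yl] ketone
Conditions: (n-Pr)4N[RuO4] (cat.), NMO, 4 Å MS, CH2Cl2, rt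
Reagents that add atoms: none
Why: Ley–Griffith oxidation of the only free alcohol gives the truly C2-symmetric C8 ketone under neutral conditions that should not epimerise the α-alkoxy centres.

Step 3
Reactants: 3 C8 ketone
Product: 6 MOM-protected α-ketol methyl ketone, via lithium alkoxide 4 (not isolated), via MOM enol ether 5 (not isolated)
Conditions: ethyl vinyl ether, t-BuLi, THF, −78 → 0 °C; 3, −78 °C; MOMCl, DMPU, −78 °C → rt; 0.5 M aq. oxalic acid, THF, 0 °C
Reagents that add atoms: ethyl vinyl ether, C=COCC; chloromethyl methyl ether, COCCl; water, O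
Why: 1,2-Addition of an acyl anion equivalent to a ketone whose two faces are homotopic can give only one product (C8 is not yet stereogenic), the alkoxide is capped by Williamson-type O-alkylation, and the enol ether hydrolyses far faster than the ketals or the MOM acetal.

Step 4
Reactants: 6 methyl ketone
Product: 7 enol triflate
Conditions: KN(SiMe3)2, THF, −78 °C; PhNTf2, −78 → 0 °C
Reagents that add atoms: N-phenylbis(trifluoromethanesulfonimide), O=S(=O)(C(F)(F)F)N(c1ccccc1)S(=O)(=O)C(F)(F)F
Why: Kinetic enolisation can only take place at the methyl group because C8 is quaternary, and O-sulfonylation of that enolate gives the 1,1-disubstituted vinyl triflate.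

Step 5
Reactants: 7 enol triflate
Product: 8 tetraol
Conditions: AcOH/H2O 4:1, 40 °C
Reagents that add atoms: none
Why: Acid-catalysed ketal hydrolysis removes both dioxolanes under conditions that a MOM acetal and a vinyl triflate tolerate.

Step 6
Reactants: 8 tetraol
Product: 10 bis-epoxide vinyl triflate, via bis-tosylate 9 (not isolated)
Conditions: TsCl, Bu2SnO (cat.), Et3N, CH2Cl2, 0 °C; then K2CO3, MeOH, 0 °C
Reagents that add atoms: p-toluenesulfonyl chloride, Cc1ccc(cc1)S(=O)(=O)Cl (its atoms stay in 9 only)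
Why: Stannylene-catalysed regioselective primary tosylation followed by Williamson-type 3-exo-tet closure makes both epoxides with retention at C7 and C9, because only the C6–O and C10–O bonds are broken.

Step 7
Reactants: 10 bis-epoxide vinyl triflate
Product: 12 α-methylene-γ-lactone epoxide, via magnesium acrylate 11 (not isolated)
Conditions: PdCl2(PPh3)2 (cat.), CO2 (1 atm), n-Bu4NBF4, DMF, undivided cell, carbon-felt cathode, Mg anode, constant current, 2.2 F/mol, 0 °C; current off, 45 °C; aq. NH4Cl
Reagents that add atoms: carbon dioxide, O=C=O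
Why: Zerovalent palladium inserts into the C17–OTf bond, two-electron reduction of the cationic divalent vinylpalladium at the cathode gives a vinyl anion equivalent that adds to CO2 (new C17–C19 bond), and the carboxylate, paired with Mg2+ from the anode, opens one Mg2+-activated epoxide at C7 (new O–C7 bond) once the current is off and the cell is warmed. The closest known reaction types are the palladium-catalysed electrocarboxylation of vinyl triflates at a sacrificial magnesium anode and the lactonisation of 4,5-epoxy carboxylates. The γ-lactone closes in the 5-exo-tet mode, preferred over 6-endo attack at C6. C7 is set by stereospecific SN2 inversion of the arabitol-derived epoxide carbon, and C8, non-stereogenic in 10, becomes stereogenic through the choice between the two diastereotopic homochiral arms. The step needs arm selectivity, secured because the favoured transition state places the C6 methylene cis to the small OMOM group and trans to the branched oxiranyl carbon on the forming ring, and it needs chemoselectivity, secured because simple epoxides are inert to zerovalent palladium and to the working potential and only one carboxylate is available, so the C9–C10 epoxide survives. Keeping the cell cold during electrolysis postpones lactonisation, so that the reducible α-methylene lactone never meets the working cathode.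

Step 8
Reactants: 12 α-methylene-γ-lactone epoxide
Product: 13 C6 TBDPS ether
Conditions: TBDPSCl, imidazole, CH2Cl2, 0 °C → rt
Reagents that add atoms: tert-butyldiphenylsilyl chloride, CC(C)(C)[Si](Cl)(c1ccccc1)c1ccccc1
Why: Standard silylation of the only free (primary) hydroxyl.

Step 9
Reactants: 13 C6 TBDPS ether
Product: 14 α-keto lactone
Conditions: O3, CH2Cl2, −78 °C; Me2S
Reagents that add atoms: ozone, [O-][O+]=O
Why: Ozonolysis of the only C=C bond present removes the exocyclic methylene and gives a non-enolisable C17 ketone.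

Step 10
Reactants: 14 α-keto lactone
Product: 15 C17 tertiary alcohol
Conditions: MeMgBr, CH2Cl2/Et2O, −78 °C
Reagents that add atoms: methylmagnesium bromide, C[Mg]Br
Why: Cram-chelate-controlled Grignard addition, in which magnesium bridges the C17 ketone and the C8 OMOM oxygen and thereby turns the oxiranyl branch (C9) perpendicular to the carbonyl plane, so that methyl (C18) enters from the opposite, upper face and O17 ends trans to O8, the doubly activated ketone reacting faster than lactone or epoxide at this temperature.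

Step 11
Reactants: 15 C17 tertiary alcohol
Product: 16 C9,C10 diol
Conditions: HClO4 (cat.), THF/H2O, 0 °C
Reagents that add atoms: water, O
Why: Acid-catalysed epoxide hydrolysis by SN2 attack of water at the unhindered terminal C10, so that the C9–O bond and its configuration are kept.

Step 12
Reactants: 16 C9,C10 diol; 17 2-(triphenylphosphoranylidene)propanal
Product: 19 γ-hydroxy E-enal, via α-hydroxy aldehyde 18 (not isolated)
Conditions: TEMPO (cat.), PhI(OAc)2, CH2Cl2, 0 °C → rt; then 17, toluene, 60 °C
Reagents that add atoms: none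
Why: Tandem oxidation–Wittig reaction, in which the oxoammonium oxidant selects the primary alcohol and the stabilised ylide traps the sensitive aldehyde to give the E-trisubstituted enal (C9 cis to the C15 methyl).

Step 13
Reactants: 19 γ-hydroxy E-enal
Product: 20 C9 acetate (dienophile)
Conditions: Ac2O, pyridine, DMAP (cat.), CH2Cl2, 0 °C
Reagents that add atoms: acetic anhydride, CC(=O)OC(C)=O
Why: DMAP-catalysed acetylation of the only secondary alcohol installs the final C9 acetate, stops any migration of the lactone from O7 to O9, and leaves the hindered tertiary C17 hydroxyl untouched.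

Step 14
Reactants: 21 (E)-pent-2-enal
Product: 22 (1E,3E)-penta-1,3-dien-1-yl acetate
Conditions: isopropenyl acetate, TsOH (cat.), reflux, distillation
Reagents that add atoms: isopropenyl acetate, CC(=C)OC(C)=O
Why: Acid-catalysed enol acetylation of the extended enol, of which only the (1E,3E)-isomer can reach the s-cis form needed in step 15.

Step 15
Reactants: 20 dienophile; 22 acetoxydiene
Product: 23 cyclohexene adduct
Conditions: BF3·OEt2, CH2Cl2, −78 → −30 °C
Reagents that add atoms: none
Why: Lewis acid-promoted normal-demand Diels–Alder reaction in which the acyloxy donor directs the ortho orientation (C14 to C1, C11 to C10), the E-dienophile geometry makes the C15 methyl and C9 cis, and A(1,3) strain against the C15 methyl holds H9 in the alkene plane so that the diene adds anti to the bulky quaternary C8, which sets C1 and C10.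

Step 16
Reactants: 23 cyclohexene adduct
Product: 24 cyclohexa-1,3-diene aldehyde
Conditions: Pd(PPh3)4 (cat.), Et3N, THF, 60 °C
Reagents that add atoms: none
Why: Palladium-catalysed 1,4-elimination of an allylic acetate (Tsuji–Trost ionisation by zerovalent palladium anti to OAc, then syn β-hydride elimination of H11, which is trans to OAc), unambiguous because C1 is quaternary and offers no other β-hydrogen.

Step 17
Reactants: 24 cyclohexa-1,3-diene aldehyde
Product: 25 C11,C12 cis-diol
Conditions: OsO4 (cat.), NMO (1 equiv), acetone/H2O, 0 °C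
Reagents that add atoms: N-methylmorpholine N-oxide, C[N+]1([O-])CCOCC1; water, O
Why: Upjohn dihydroxylation picks the more electron-rich trisubstituted C11=C12 bond of the diene and adds syn from the face opposite the C15 methyl and the bulky C9 branch, which sets C11 and C12.

Step 18
Reactants: 25 C11,C12 cis-diol
Product: 26 C11,C12 acetonide aldehyde
Conditions: 2-methoxypropene, PPTS (cat.), CH2Cl2, 0 °C
Reagents that add atoms: 2-methoxypropene, COC(C)=C
Why: Acid-catalysed acetonide formation is specific for the cis-1,2-diol and leaves the isolated tertiary C17 hydroxyl free.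

Step 19
Reactants: 26 C11,C12 acetonide aldehyde
Product: 27 C2 alcohol with C3 OMOM and a vinyl group
Conditions: allyl methoxymethyl ether, s-BuLi, THF, −78 °C; (−)-Ipc2BOMe; BF3·OEt2; 26, −78 → −20 °C; H2O2, pH 7 buffer, 0 °C
Reagents that add atoms: allyl methoxymethyl ether, C=CCOCOC
Why: Brown-type asymmetric (Z)-γ-alkoxyallylboration through a chair Zimmerman–Traxler transition state, in which the Z-geometry gives the 2,3-syn relationship and the isopinocampheyl groups derived from (+)-α-pinene direct attack to the Si face of the aldehyde, which sets C2 and C3.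

Step 20
Reactants: 27 C2 alcohol
Product: 28 C2 acetate
Conditions: Ac2O, Et3N, DMAP, CH2Cl2, rt
Reagents that add atoms: acetic anhydride, CC(=O)OC(C)=O
Why: DMAP-catalysed acetylation of the only secondary alcohol installs the final C2 acetate.

Step 21
Reactants: 28 C2 acetate
Product: 29 C6 primary alcohol
Conditions: TBAF, AcOH, THF, rt
Reagents that add atoms: none
Why: Buffered fluoride desilylation removes the silyl ether without acyl migration or loss of the acetal protecting groups.

Step 22
Reactants: 29 C6 primary alcohol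
Product: 30 C6 aldehyde
Conditions: Dess–Martin periodinane, pyridine, CH2Cl2, 0 °C
Reagents that add atoms: none
Why: Dess–Martin oxidation under buffered, non-basic conditions should give the α-acyloxy aldehyde without epimerisation at C7 or β-elimination of the C8 OMOM group.

Step 23
Reactants: 30 C6 aldehyde
Product: 31 (Z)-vinyl iodide
Conditions: EtPPh3I, n-BuLi, THF, rt; I2, −78 °C; NaN(SiMe3)2, −20 °C; 30, −78 °C
Reagents that add atoms: ethyltriphenylphosphonium iodide, CC[P+](c1ccccc1)(c1ccccc1)c1ccccc1.[I-]; iodine, II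
Why: Stork–Zhao-type Wittig olefination with the non-stabilised α-iodoethylidene ylide gives kinetically the Z-trisubstituted vinyl iodide (I cis to C7), which fixes the C5=C6 geometry and brings in C5 and C16.

Step 24
Reactants: 31 (Z)-vinyl iodide
Product: 33 C4 aldehyde, via terminal diol 32 (not isolated)
Conditions: OsO4 (cat.), NMO, acetone/H2O, 0 °C; then NaIO4, rt
Reagents that add atoms: N-methylmorpholine N-oxide, C[N+]1([O-])CCOCC1; water, O
Why: Lemieux–Johnson-type cleavage, in which the monosubstituted terminal alkene should be osmylated faster than the cis-disubstituted C13=C14 bond next to quaternary C1 and than the electron-poor trisubstituted vinyl iodide.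

Step 25
Reactants: 33 C4 aldehyde
Product: 34 macrocyclic (4S)-allylic alcohol
Conditions: CrCl2 (excess), NiCl2 (cat.), THF/DMF, high dilution, rt
Reagents that add atoms: none
Why: Nozaki–Hiyama–Kishi macrocyclisation, in which zerovalent nickel inserts into the C5–I bond with retention of the Z geometry, the derived vinylchromium tolerates esters, lactone and free tertiary hydroxyl and adds to the C4 aldehyde, and chelation of trivalent chromium by the aldehyde and C3 OMOM oxygens should steer attack to the face that gives the 3,4-syn (4S) alcohol.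

Step 26
Reactants: 34 macrocyclic (4S)-allylic alcohol
Product: 35 C4 hexanoate
Conditions: hexanoic anhydride, Et3N, DMAP (cat.), CH2Cl2, 0 °C
Reagents that add atoms: hexanoic anhydride, CCCCCC(=O)OC(=O)CCCCC
Why: DMAP-catalysed acylation of the only secondary hydroxyl in the molecule.

Step 27
Reactants: 35 C4 hexanoate
Product: 36 CNP0153048.1
Conditions: TFA/H2O 9:1, CH2Cl2, 0 °C
Reagents that add atoms: none
Why: Acid-catalysed hydrolysis of all three acetal-type groups (C3 and C8 MOM ethers, C11,C12 acetonide) in one operation, under acidic conditions in which ester migration to the freed C3 hydroxyl is slow.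

Compound list
1 | D-arabitol, (2R,4R)-pentane-1,2,3,4,5-pentol (becomes C6–C10) | OC([C@H](O)CO)[C@H](O)CO | starting material
2 | 1,2:4,5-bis-O-(pentan-3-ylidene)-D-arabitol | OC([C@H]1COC(CC)(CC)O1)[C@H]1COC(CC)(CC)O1 | intermediate
3 | bis[(4R)-2,2-diethyl-1,3-dioxolan-4-yl] ketone | O=C([C@H]1COC(CC)(CC)O1)[C@H]1COC(CC)(CC)O1 | intermediate
4 | lithium alkoxide of the 1-ethoxyvinyl adduct of 3 | [Li]OC(C(=C)OCC)([C@H]1COC(CC)(CC)O1)[C@H]1COC(CC)(CC)O1 | intermediate
5 | C8 MOM ether of the 1-ethoxyvinyl adduct | C=C(OCC)C(OCOC)([C@H]1COC(CC)(CC)O1)[C@H]1COC(CC)(CC)O1 | intermediate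
6 | 1,1-bis[(4R)-2,2-diethyl-1,3-dioxolan-4-yl]-1-(methoxymethoxy)propan-2-one | CC(=O)C(OCOC)([C@H]1COC(CC)(CC)O1)[C@H]1COC(CC)(CC)O1 | intermediate
7 | 3,3-bis[(4R)-2,2-diethyl-1,3-dioxolan-4-yl]-3-(methoxymethoxy)prop-1-en-2-yl triflate | C=C(OS(=O)(=O)C(F)(F)F)C(OCOC)([C@H]1COC(CC)(CC)O1)[C@H]1COC(CC)(CC)O1 | intermediate
8 | tetraol from 7 (both ketals removed) | C=C(OS(=O)(=O)C(F)(F)F)C(OCOC)([C@H](O)CO)[C@H](O)CO | intermediate
9 | bis(primary tosylate) of 8 | C=C(OS(=O)(=O)C(F)(F)F)C(OCOC)([C@H](O)COS(=O)(=O)c1ccc(C)cc1)[C@H](O)COS(=O)(=O)c1ccc(C)cc1 | intermediate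
10 | 3-(methoxymethoxy)-3,3-bis[(2R)-oxiran-2-yl]prop-1-en-2-yl triflate | C=C(OS(=O)(=O)C(F)(F)F)C(OCOC)([C@H]1CO1)[C@H]1CO1 | intermediate
11 | 2-substituted acrylate from 10 (magnesium salt, drawn as the carboxylate) | [O-]C(=O)C(=C)C(OCOC)([C@H]1CO1)[C@H]1CO1 | intermediate
12 | α-methylene-γ-lactone: (7S)-CH2OH and C8 OMOM cis on the ring, (R)-oxiranyl (C9–C10) on C8 trans to C6 | OC[C@@H]1OC(=O)C(=C)[C@@]1(OCOC)[C@H]1CO1 | intermediate
13 | C6 TBDPS ether of 12 | CC(C)(C)[Si](c1ccccc1)(c1ccccc1)OC[C@@H]1OC(=O)C(=C)[C@@]1(OCOC)[C@H]1CO1 | intermediate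
14 | α-keto lactone (C17 ketone) | CC(C)(C)[Si](c1ccccc1)(c1ccccc1)OC[C@@H]1OC(=O)C(=O)[C@@]1(OCOC)[C@H]1CO1 | intermediate
15 | C17 tertiary alcohol (C18 methyl cis to OMOM, O17 trans to O8) | CC(C)(C)[Si](c1ccccc1)(c1ccccc1)OC[C@@H]1OC(=O)[C@@](C)(O)[C@@]1(OCOC)[C@H]1CO1 | intermediate
16 | C9,C10 diol | CC(C)(C)[Si](c1ccccc1)(c1ccccc1)OC[C@@H]1OC(=O)[C@@](C)(O)[C@@]1(OCOC)[C@H](O)CO | intermediate
17 | 2-(triphenylphosphoranylidene)propanal (brings C1, C2, C15) | CC(C=O)=P(c1ccccc1)(c1ccccc1)c1ccccc1 | starting material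
18 | C10 α-hydroxy aldehyde | CC(C)(C)[Si](c1ccccc1)(c1ccccc1)OC[C@@H]1OC(=O)[C@@](C)(O)[C@@]1(OCOC)[C@H](O)C=O | intermediate
19 | (E)-enal C10=C1(CH3)–CHO with free C9 OH | CC(C)(C)[Si](c1ccccc1)(c1ccccc1)OC[C@@H]1OC(=O)[C@@](C)(O)[C@@]1(OCOC)[C@H](O)/C=C(\C)C=O | intermediate
20 | C9 acetate of 19 | CC(C)(C)[Si](c1ccccc1)(c1ccccc1)OC[C@@H]1OC(=O)[C@@](C)(O)[C@@]1(OCOC)[C@H](OC(C)=O)/C=C(\C)C=O | intermediate
21 | (E)-pent-2-enal | CC/C=C/C=O | starting material
22 | (1E,3E)-penta-1,3-dien-1-yl acetate (brings C11–C14, C20) | C/C=C/C=C/OC(C)=O | intermediate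
23 | Diels–Alder adduct (C12=C13; C14 OAc, C11 CH3 and C2 aldehyde cis) | CC(C)(C)[Si](c1ccccc1)(c1ccccc1)OC[C@@H]1OC(=O)[C@@](C)(O)[C@@]1(OCOC)[C@H](OC(C)=O)[C@H]1[C@H](C)C=C[C@H](OC(C)=O)[C@]1(C)C=O | intermediate
24 | cyclohexa-1,3-diene (C11=C12–C13=C14) aldehyde | CC(C)(C)[Si](c1ccccc1)(c1ccccc1)OC[C@@H]1OC(=O)[C@@](C)(O)[C@@]1(OCOC)[C@H](OC(C)=O)[C@H]1C(C)=CC=C[C@]1(C)C=O | intermediate
25 | C11,C12 cis-diol aldehyde | CC(C)(C)[Si](c1ccccc1)(c1ccccc1)OC[C@@H]1OC(=O)[C@@](C)(O)[C@@]1(OCOC)[C@H](OC(C)=O)[C@H]1[C@](C)(O)[C@H](O)C=C[C@]1(C)C=O | intermediate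
26 | C11,C12 acetonide aldehyde | CC(C)(C)[Si](c1ccccc1)(c1ccccc1)OC[C@@H]1OC(=O)[C@@](C)(O)[C@@]1(OCOC)[C@H](OC(C)=O)[C@H]1[C@]2(C)OC(C)(C)O[C@@H]2C=C[C@]1(C)C=O | intermediate
27 | (2R)-alcohol, (3R)-OMOM, terminal vinyl | CC(C)(C)[Si](c1ccccc1)(c1ccccc1)OC[C@@H]1OC(=O)[C@@](C)(O)[C@@]1(OCOC)[C@H](OC(C)=O)[C@H]1[C@]2(C)OC(C)(C)O[C@@H]2C=C[C@]1(C)[C@@H](O)[C@H](OCOC)C=C | intermediate
28 | C2 acetate of 27 | CC(C)(C)[Si](c1ccccc1)(c1ccccc1)OC[C@@H]1OC(=O)[C@@](C)(O)[C@@]1(OCOC)[C@H](OC(C)=O)[C@H]1[C@]2(C)OC(C)(C)O[C@@H]2C=C[C@]1(C)[C@@H](OC(C)=O)[C@H](OCOC)C=C | intermediate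
29 | C6 primary alcohol | OC[C@@H]1OC(=O)[C@@](C)(O)[C@@]1(OCOC)[C@H](OC(C)=O)[C@H]1[C@]2(C)OC(C)(C)O[C@@H]2C=C[C@]1(C)[C@@H](OC(C)=O)[C@H](OCOC)C=C | intermediate
30 | C6 aldehyde | O=C[C@@H]1OC(=O)[C@@](C)(O)[C@@]1(OCOC)[C@H](OC(C)=O)[C@H]1[C@]2(C)OC(C)(C)O[C@@H]2C=C[C@]1(C)[C@@H](OC(C)=O)[C@H](OCOC)C=C | intermediate
31 | (Z)-vinyl iodide C6H=C5(I)CH3 | I/C(C)=C\[C@@H]1OC(=O)[C@@](C)(O)[C@@]1(OCOC)[C@H](OC(C)=O)[C@H]1[C@]2(C)OC(C)(C)O[C@@H]2C=C[C@]1(C)[C@@H](OC(C)=O)[C@H](OCOC)C=C | intermediate
32 | terminal 1,2-diol from the vinyl group (new carbinol centre undefined) | I/C(C)=C\[C@@H]1OC(=O)[C@@](C)(O)[C@@]1(OCOC)[C@H](OC(C)=O)[C@H]1[C@]2(C)OC(C)(C)O[C@@H]2C=C[C@]1(C)[C@@H](OC(C)=O)[C@H](OCOC)C(O)CO | intermediate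
33 | C4 aldehyde–vinyl iodide | I/C(C)=C\[C@@H]1OC(=O)[C@@](C)(O)[C@@]1(OCOC)[C@H](OC(C)=O)[C@H]1[C@]2(C)OC(C)(C)O[C@@H]2C=C[C@]1(C)[C@@H](OC(C)=O)[C@H](OCOC)C=O | intermediate
34 | macrocyclic (4S)-allylic alcohol | O[C@H]1/C(C)=C\[C@@H]2OC(=O)[C@@](C)(O)[C@@]2(OCOC)[C@H](OC(C)=O)[C@H]2[C@]3(C)OC(C)(C)O[C@@H]3C=C[C@]2(C)[C@@H](OC(C)=O)[C@@H]1OCOC | intermediate
35 | C4 hexanoate | CCCCCC(=O)O[C@H]1/C(C)=C\[C@@H]2OC(=O)[C@@](C)(O)[C@@]2(OCOC)[C@H](OC(C)=O)[C@H]2[C@]3(C)OC(C)(C)O[C@@H]3C=C[C@]2(C)[C@@H](OC(C)=O)[C@@H]1OCOC | intermediate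
36 | CNP0153048.1 | CCCCCC(=O)O[C@H]1/C(C)=C\[C@@H]2OC(=O)[C@@](C)(O)[C@@]2(O)[C@H](OC(C)=O)[C@H]2[C@](C)(O)[C@H](O)C=C[C@]2(C)[C@@H](OC(C)=O)[C@@H]1O | target

Total step count: 27. Longest linear sequence: 26 (steps 1–13 and 15–27).

Steps most likely to fail

1. Step 7.
- Risk: the vinyl anion equivalent may expel the neighbouring OMOM group or be protonated before it meets CO2. The product may be reduced further at the cathode. The two diastereotopic epoxide arms may be discriminated poorly.
- Fallback (the carbonyl carbon comes from CO through an acylpalladium, with no carbanion and no cell): starting from 10, palladium-catalysed alkoxycarbonylation (Pd(OAc)2, dppp, CO 1 atm, 2-(trimethylsilyl)ethanol, Et3N, DMF) should give the 2-(trimethylsilyl)ethyl acrylate F1. Fluoride (TBAF, THF, 0 → 40 °C) then unmasks the carboxylate, which closes onto C7 as in the main route. The sequence rejoins at 12.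

2. Step 15.
- Risk: cycloaddition of the hindered trisubstituted enal may be sluggish. Regiocontrol may erode, because the acetoxy- and methyl-bearing diene termini are donors of similar strength.
- Fallback (a more strongly polarised diene and a later exchange of the leaving group): starting from 21, soft enolisation (TMSOTf, Et3N) should give (1E,3E)-1-(trimethylsilyloxy)penta-1,3-diene F2. Its cycloaddition to 20 should give the allylic silyl ether adduct F3. Aqueous citric acid should release the C14 allylic alcohol F4. Acetylation (Ac2O, pyridine) rejoins the route at 23.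

3. Step 25.
- Risk: facial selectivity at the C4 aldehyde may be poor during ring closure if the non-chelated Felkin–Anh mode wins.
- Fallback (invert instead of retain): starting from 33, the same ring closure would then deliver the (4R)-epimeric macrocyclic alcohol F5. Mitsunobu esterification with hexanoic acid (PPh3, DIAD, toluene, 0 °C) installs the hexanoate with SN2 inversion. This replaces step 26 and rejoins the route at 35.

Further compounds
F1 | step 7 | 2-(trimethylsilyl)ethyl 2-{(methoxymethoxy)bis[(2R)-oxiran-2-yl]methyl}acrylate | C=C(C(=O)OCC[Si](C)(C)C)C(OCOC)([C@H]1CO1)[C@H]1CO1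
F2 | step 15 | (1E,3E)-1-(trimethylsilyloxy)penta-1,3-diene | C/C=C/C=C/O[Si](C)(C)C
F3 | step 15 | Diels–Alder adduct with C14 OTMS | CC(C)(C)[Si](c1ccccc1)(c1ccccc1)OC[C@@H]1OC(=O)[C@@](C)(O)[C@@]1(OCOC)[C@H](OC(C)=O)[C@H]1[C@H](C)C=C[C@H](O[Si](C)(C)C)[C@]1(C)C=O
F4 | step 15 | C14 allylic alcohol | CC(C)(C)[Si](c1ccccc1)(c1ccccc1)OC[C@@H]1OC(=O)[C@@](C)(O)[C@@]1(OCOC)[C@H](OC(C)=O)[C@H]1[C@H](C)C=C[C@H](O)[C@]1(C)C=O
F5 | step 25 | (4R)-epimer of macrocyclic alcohol 34 | O[C@@H]1/C(C)=C\[C@@H]2OC(=O)[C@@](C)(O)[C@@]2(OCOC)[C@H](OC(C)=O)[C@H]2[C@]3(C)OC(C)(C)O[C@@H]3C=C[C@]2(C)[C@@H](OC(C)=O)[C@@H]1OCOC
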